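**Plan**
- Retrosynthesis: the only ring is the 14-membered carbocycle. It holds the 1,5-diene unit C12(Me)=C11H–C10H2–C9H2–C8(Me)=C7H, so the C10–C11 bond (vinylic CH to its allylic CH2) is cut first. This leaves an (E)-alkenyl iodide at C11 and a primary borane at C10 that comes from the terminal vinyl group (C9=C10) of a (Z)-3-methyl-1,3-diene.
- Further cuts: the skipped diene at C5–C6 (alkenylalane + (Z)-allylic chloride), both C(Me)=CH units back to terminal alkynes (carboalumination), and the C2–C3 and C13–C14 bonds next to the carbinol (two propargyl-anion openings at a 2-substituted glycidyl tosylate).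
- Forward: (R)-citronellal → α-methylene aldehyde → allylic alcohol → epoxy tosylate → first homopropargyl arm → second arm → allylic oxidation of the side chain → skipped dienyne → (Z)-diene → alkenyl iodide → ring closure, the ring arising last.
- Stereochemistry: the side-chain methine comes from (R)-citronellal. The carbinol centre comes from Sharpless epoxidation with L-(+)-tartrate, combined with the order in which the two near-identical arms are attached. The Z olefin comes from commercial (Z)-enynol, and the three E olefins from two syn-carboaluminations and SeO2 oxidation of the E methyl.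

Key step: step 13

Remark: (R)-citronellal and the (Z)-enynol are taken as the commercial single isomers; from step 8 on both hydroxyls are carried unprotected, so the organoaluminium and borane steps use extra equivalents; the carbinol descriptor alternates between R and S only through CIP priority changes, the centre being untouched after step 5.

Step 1
Reactants: 1 (2Z)-3-methylpent-2-en-4-yn-1-ol
Product: 3 (2Z)-3-methyl-5-(trimethylsilyl)pent-2-en-4-yn-1-ol, via O,C-bis(trimethylsilyl) derivative 2 (not isolated)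
Conditions: n-BuLi (2.1 equiv), THF, −78 °C; TMSCl (2.2 equiv), −78 °C → rt; then 1 M HCl (aq), rt
Reagents that add atoms: chlorotrimethylsilane, C[Si](C)(C)Cl
Why: Double deprotonation gives the alkoxide/acetylide, both are silylated, and dilute acid hydrolyses only the O–Si bond, so the alkyne is capped for the later zerovalent-palladium step and the Z olefin is untouched (C-silylation of a terminal alkyne).

Step 2
Reactants: 3 (2Z)-3-methyl-5-(trimethylsilyl)pent-2-en-4-yn-1-ol
Product: 5 [(3Z)-5-chloro-3-methylpent-3-en-1-yn-1-yl]trimethylsilane, via allylic mesylate 4 (not isolated)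
Conditions: MsCl, LiCl, 2,4,6-collidine, DMF, 0 °C
Reagents that add atoms: lithium chloride, [Li+].[Cl-]
Why: The primary allylic mesylate is displaced by chloride in an SN2 reaction at the CH2 carbon under buffered, non-ionising conditions, which should keep both the position and the Z geometry of the trisubstituted olefin (mesylate-to-chloride exchange).

Step 3
Reactants: 6 (3R)-3,7-dimethyloct-6-enal ((R)-citronellal)
Product: 7 (3R)-3,7-dimethyl-2-methylideneoct-6-enal
Conditions: 37% aq. HCHO, pyrrolidine (10 mol%), propionic acid (10 mol%), i-PrOH, 45 °C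
Reagents that add atoms: formaldehyde, C=O
Why: Amine-catalysed Mannich condensation with formaldehyde and elimination gives the α-methylene aldehyde; the adjacent methine hydrogen is not acidic in the cross-conjugated enal, so the R centre should survive (α-methylenation of an aldehyde).

Step 4
Reactants: 7 (3R)-3,7-dimethyl-2-methylideneoct-6-enal
Product: 8 (3R)-3,7-dimethyl-2-methylideneoct-6-en-1-ol
Conditions: NaBH4, CeCl3·7H2O, MeOH, 0 °C
Reagents that add atoms: none
Why: Luche reduction delivers hydride to the cerium-activated carbonyl in a 1,2-sense and gives the 2-substituted allylic alcohol without conjugate reduction.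

Step 5
Reactants: 8 (3R)-3,7-dimethyl-2-methylideneoct-6-en-1-ol
Product: 10 [(2R)-2-[(2R)-6-methylhept-5-en-2-yl]oxiran-2-yl]methyl 4-methylbenzenesulfonate, via (2S)-epoxy alcohol 9 (not isolated)
Conditions: Ti(OiPr)4 (10 mol%), L-(+)-diethyl tartrate (12 mol%), t-BuOOH, 4 Å MS, CH2Cl2, −20 °C; then P(OMe)3; Et3N, DMAP (cat.), TsCl, −20 → 0 °C
Reagents that add atoms: tert-butyl hydroperoxide, CC(C)(C)OO; 4-methylbenzenesulfonyl chloride, Cc1ccc(cc1)S(=O)(=O)Cl
Why: Sharpless asymmetric epoxidation of the 1,1-disubstituted allylic alcohol with the L-(+)-tartrate titanium complex should put oxygen on the face that gives the 2S epoxy alcohol under reagent control (the remote trisubstituted olefin is not an allylic alcohol and stays); in-situ tosylation traps the sensitive epoxy alcohol as a bis-electrophile, and this step sets the future carbinol stereocentre (S becomes R on tosylation only by priority change).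

Step 6
Reactants: 10 [(2R)-2-[(2R)-6-methylhept-5-en-2-yl]oxiran-2-yl]methyl 4-methylbenzenesulfonate; 11 tri(propan-2-yl)(prop-1-yn-1-yl)silane
Product: 13 {4-[(2S)-2-[(2R)-6-methylhept-5-en-2-yl]oxiran-2-yl]but-1-yn-1-yl}tri(propan-2-yl)silane, via tosyloxy tertiary alcohol 12 (not isolated)
Conditions: 11, n-BuLi, THF, −20 °C; then 10, BF3·OEt2, −78 °C; then K2CO3, MeOH, rt
Reagents that add atoms: none
Why: The silyl-propargyl lithium opens the BF3-activated epoxide at its CH2 carbon (the neopentyl-type tosylate is far slower in SN2) and carbonate then closes the tertiary alkoxide onto the tosylate (3-exo-tet), so the carbinol C–O bond is never broken and the configuration from step 5 is kept while the first arm sits on the former epoxide carbon (epoxide opening by a propargyl anion equivalent).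

Step 7
Reactants: 13 {4-[(2S)-2-[(2R)-6-methylhept-5-en-2-yl]oxiran-2-yl]but-1-yn-1-yl}tri(propan-2-yl)silane; 14 trimethyl(prop-1-yn-1-yl)silane
Product: 16 (5S)-5-[(2R)-6-methylhept-5-en-2-yl]-1-[tri(propan-2-yl)silyl]nona-1,8-diyn-5-ol, via bis-silylated diynol 15 (not isolated)
Conditions: 14, n-BuLi, THF, −78 → −20 °C; then 13, BF3·OEt2, −78 °C; then K2CO3, MeOH, rt
Reagents that add atoms: none
Why: The same opening at the CH2 terminus of the new 2,2-disubstituted epoxide attaches the second homopropargyl arm to the former CH2OH carbon, which fixes the tertiary carbinol with the two arms told apart; methanolysis removes only the trimethylsilyl group and leaves the triisopropylsilyl alkyne protected.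

Step 8
Reactants: 16 (5S)-5-[(2R)-6-methylhept-5-en-2-yl]-1-[tri(propan-2-yl)silyl]nona-1,8-diyn-5-ol
Product: 17 (2E,6R,7S)-7-(but-3-yn-1-yl)-2,6-dimethyl-11-[tri(propan-2-yl)silyl]undec-2-en-10-yne-1,7-diol
Conditions: SeO2 (0.3 equiv), t-BuOOH, salicylic acid (cat.), CH2Cl2, rt
Reagents that add atoms: selenium dioxide (oxygen carrier), O=[Se]=O; tert-butyl hydroperoxide (terminal oxidant), CC(C)(C)OO
Why: Riley allylic oxidation (ene reaction, then [2,3]-sigmatropic shift) at the only olefin attacks the E methyl of the isopropylidene group and should give the E allylic alcohol, the alkynes and the tertiary alcohol being inert at room temperature.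

Step 9
Reactants: 17 (2E,6R,7S)-7-(but-3-yn-1-yl)-2,6-dimethyl-11-[tri(propan-2-yl)silyl]undec-2-en-10-yne-1,7-diol; 5 [(3Z)-5-chloro-3-methylpent-3-en-1-yn-1-yl]trimethylsilane
Product: 19 (2E,6R,7S,10E,13Z)-2,6,10,14-tetramethyl-7-{4-[tri(propan-2-yl)silyl]but-3-yn-1-yl}-16-(trimethylsilyl)hexadeca-2,10,13-trien-15-yne-1,7-diol, via alkenyldimethylalane 18 (not isolated)
Conditions: Me3Al (5 equiv), Cp2ZrCl2 (0.5 equiv), CH2Cl2, 0 °C → rt; volatiles off; then 5, Pd(PPh3)4 (5 mol%), THF, rt
Reagents that add atoms: trimethylaluminium, C[Al](C)C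
Why: Zirconium-catalysed Negishi carboalumination adds Me–Al syn across the free terminal alkyne with aluminium on the terminal carbon (E alkenylalane; the hindered silyl alkyne should not react), and zerovalent palladium couples it with the allylic chloride at the primary allyl terminus with retention of both olefin geometries, as in the alkenylalane–allyl halide coupling used for terpenoid 1,4-dienes.

Step 10
Reactants: 19 (2E,6R,7S,10E,13Z)-2,6,10,14-tetramethyl-7-{4-[tri(propan-2-yl)silyl]but-3-yn-1-yl}-16-(trimethylsilyl)hexadeca-2,10,13-trien-15-yne-1,7-diol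
Product: 20 (2E,6R,7R,10E,13Z)-7-(but-3-yn-1-yl)-2,6,10,14-tetramethylhexadeca-2,10,13-trien-15-yne-1,7-diol
Conditions: TBAF (3 equiv), THF, 0 °C → rt
Reagents that add atoms: none
Why: Fluoride cleaves both alkynyl C–Si bonds and frees the conjugated enyne terminus and the isolated terminal alkyne, no other group being fluoride-sensitive (protodesilylation).

Step 11
Reactants: 20 (2E,6R,7R,10E,13Z)-7-(but-3-yn-1-yl)-2,6,10,14-tetramethylhexadeca-2,10,13-trien-15-yne-1,7-diol
Product: 21 (2E,6R,7R,10E,13Z)-7-(but-3-yn-1-yl)-2,6,10,14-tetramethylhexadeca-2,10,13,15-tetraene-1,7-diol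
Conditions: Zn dust activated with Cu(OAc)2 and AgNO3, MeOH/H2O, rt → 40 °C
Reagents that add atoms: none
Why: Copper/silver-activated zinc in aqueous methanol reduces only conjugated triple bonds, so the enyne should become the terminal (Z)-3-methyl-1,3-diene while the isolated alkyne and all olefin geometries stay (chemoselective zinc semireduction).

Step 12
Reactants: 21 (2E,6R,7R,10E,13Z)-7-(but-3-yn-1-yl)-2,6,10,14-tetramethylhexadeca-2,10,13,15-tetraene-1,7-diol
Product: 23 (2E,6R,7S,10E,13Z)-7-[(3E)-4-iodo-3-methylbut-3-en-1-yl]-2,6,10,14-tetramethylhexadeca-2,10,13,15-tetraene-1,7-diol, via alkenyldimethylalane 22 (not isolated)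
Conditions: Me3Al (5 equiv), Cp2ZrCl2 (0.5 equiv), CH2Cl2, 0 °C → rt; then I2 (1.1 equiv), THF, −30 °C, dark
Reagents that add atoms: trimethylaluminium, C[Al](C)C; iodine, II
Why: A second Negishi carboalumination of the remaining alkyne (far faster than any olefin) gives the E alkenylalane by syn addition with aluminium terminal, and iodinolysis with retention gives the E alkenyl iodide; brief contact with one equivalent of iodine at low temperature in the dark should spare the Z diene.

Step 13
Reactants: 23 (2E,6R,7S,10E,13Z)-7-[(3E)-4-iodo-3-methylbut-3-en-1-yl]-2,6,10,14-tetramethylhexadeca-2,10,13,15-tetraene-1,7-diol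
Product: 25 (1R,4E,7Z,11E)-1-[(2R,5E)-7-hydroxy-6-methylhept-5-en-2-yl]-4,8,12-trimethylcyclotetradeca-4,7,11-trien-1-ol, via B-alkyl-9-BBN borane 24 (not isolated)
Conditions: 9-BBN (3.5 equiv), THF, 0 °C → rt; then aq. Cs2CO3; slow addition (syringe pump) to PdCl2(dppf) (15 mol%), AsPh3 (30 mol%), Cs2CO3, DMF/THF/H2O, 50 °C, 0.002 M
Reagents that add atoms: none
Why: 9-BBN adds to the only monosubstituted olefin, the terminal vinyl of the diene, with boron on the CH2 terminus (the four trisubstituted olefins are far slower and the hydroxyls only consume reagent); zerovalent palladium then inserts into the C–I bond with retention, the base-activated primary alkylborate transmetalates, and reductive elimination forms the C(sp2)–C(sp3) bond. The closest known reaction type is the intramolecular B-alkyl Suzuki–Miyaura coupling used to close macrocyclic terpenoid carbocycles. The single 14-membered ring is closed by macrocyclisation at the C10–C11 bond, and slow addition at high dilution is needed so that ring closure outruns chain growth. No stereocentre is formed; the E geometry of the C11=C12 olefin is that of the alkenyl iodide and the other olefins are not touched. The step needs chemoselective hydroboration (secured by the unique terminal vinyl group), transfer of the primary alkyl group rather than the bicyclic boron ligand (inherent to 9-BBN), and reductive elimination faster than β-hydride elimination (secured by the wide-bite-angle dppf ligand with AsPh3).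

**Compound list**
1 | (2Z)-3-methylpent-2-en-4-yn-1-ol | C#C/C(C)=C\CO | starting material
2 | trimethyl{[(2Z)-3-methyl-5-(trimethylsilyl)pent-2-en-4-yn-1-yl]oxy}silane | C[Si](C)(C)C#C/C(C)=C\CO[Si](C)(C)C | intermediate
3 | (2Z)-3-methyl-5-(trimethylsilyl)pent-2-en-4-yn-1-ol | C[Si](C)(C)C#C/C(C)=C\CO | intermediate
4 | (2Z)-3-methyl-5-(trimethylsilyl)pent-2-en-4-yn-1-yl methanesulfonate | C[Si](C)(C)C#C/C(C)=C\COS(C)(=O)=O | intermediate
5 | [(3Z)-5-chloro-3-methylpent-3-en-1-yn-1-yl]trimethylsilane | C[Si](C)(C)C#C/C(C)=C\CCl | intermediate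
6 | (3R)-3,7-dimethyloct-6-enal ((R)-citronellal) | C[C@H](CCC=C(C)C)CC=O | starting material
7 | (3R)-3,7-dimethyl-2-methylideneoct-6-enal | C=C(C=O)[C@H](C)CCC=C(C)C | intermediate
8 | (3R)-3,7-dimethyl-2-methylideneoct-6-en-1-ol | C=C(CO)[C@H](C)CCC=C(C)C | intermediate
9 | [(2S)-2-[(2R)-6-methylhept-5-en-2-yl]oxiran-2-yl]methanol | OC[C@]1(CO1)[C@H](C)CCC=C(C)C | intermediate
10 | [(2R)-2-[(2R)-6-methylhept-5-en-2-yl]oxiran-2-yl]methyl 4-methylbenzenesulfonate | Cc1ccc(cc1)S(=O)(=O)OC[C@]2(CO2)[C@H](C)CCC=C(C)C | intermediate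
11 | tri(propan-2-yl)(prop-1-yn-1-yl)silane | CC#C[Si](C(C)C)(C(C)C)C(C)C | starting material
12 | (2S)-2-hydroxy-2-[(2R)-6-methylhept-5-en-2-yl]-6-[tri(propan-2-yl)silyl]hex-5-yn-1-yl 4-methylbenzenesulfonate | Cc1ccc(cc1)S(=O)(=O)OC[C@](O)(CCC#C[Si](C(C)C)(C(C)C)C(C)C)[C@H](C)CCC=C(C)C | intermediate
13 | {4-[(2S)-2-[(2R)-6-methylhept-5-en-2-yl]oxiran-2-yl]but-1-yn-1-yl}tri(propan-2-yl)silane | CC(C)[Si](C(C)C)(C(C)C)C#CCC[C@@]1(CO1)[C@H](C)CCC=C(C)C | intermediate
14 | trimethyl(prop-1-yn-1-yl)silane | CC#C[Si](C)(C)C | starting material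
15 | (5S)-5-[(2R)-6-methylhept-5-en-2-yl]-1-[tri(propan-2-yl)silyl]-9-(trimethylsilyl)nona-1,8-diyn-5-ol | C[Si](C)(C)C#CCC[C@@](O)([C@H](C)CCC=C(C)C)CCC#C[Si](C(C)C)(C(C)C)C(C)C | intermediate
16 | (5S)-5-[(2R)-6-methylhept-5-en-2-yl]-1-[tri(propan-2-yl)silyl]nona-1,8-diyn-5-ol | C#CCC[C@@](O)([C@H](C)CCC=C(C)C)CCC#C[Si](C(C)C)(C(C)C)C(C)C | intermediate
17 | (2E,6R,7S)-7-(but-3-yn-1-yl)-2,6-dimethyl-11-[tri(propan-2-yl)silyl]undec-2-en-10-yne-1,7-diol | C#CCC[C@@](O)([C@H](C)CC/C=C(\C)CO)CCC#C[Si](C(C)C)(C(C)C)C(C)C | intermediate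
18 | (E)-alkenyl(dimethyl)alane from syn Me–Al addition to the terminal alkyne of 17; both hydroxyls as dimethylaluminium alkoxides | C[Al](C)/C=C(\C)CC[C@@](O[Al](C)C)([C@H](C)CC/C=C(\C)CO[Al](C)C)CCC#C[Si](C(C)C)(C(C)C)C(C)C | intermediate
19 | (2E,6R,7S,10E,13Z)-2,6,10,14-tetramethyl-7-{4-[tri(propan-2-yl)silyl]but-3-yn-1-yl}-16-(trimethylsilyl)hexadeca-2,10,13-trien-15-yne-1,7-diol | C[Si](C)(C)C#C/C(C)=C\C/C=C(\C)CC[C@@](O)([C@H](C)CC/C=C(\C)CO)CCC#C[Si](C(C)C)(C(C)C)C(C)C | intermediate
20 | (2E,6R,7R,10E,13Z)-7-(but-3-yn-1-yl)-2,6,10,14-tetramethylhexadeca-2,10,13-trien-15-yne-1,7-diol | C#C/C(C)=C\C/C=C(\C)CC[C@@](O)([C@H](C)CC/C=C(\C)CO)CCC#C | intermediate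
21 | (2E,6R,7R,10E,13Z)-7-(but-3-yn-1-yl)-2,6,10,14-tetramethylhexadeca-2,10,13,15-tetraene-1,7-diol | C=C/C(C)=C\C/C=C(\C)CC[C@@](O)([C@H](C)CC/C=C(\C)CO)CCC#C | intermediate
22 | (E)-alkenyl(dimethyl)alane from syn Me–Al addition to the terminal alkyne of 21; both hydroxyls as dimethylaluminium alkoxides | C=C/C(C)=C\C/C=C(\C)CC[C@@](O[Al](C)C)([C@H](C)CC/C=C(\C)CO[Al](C)C)CC/C(C)=C/[Al](C)C | intermediate
23 | (2E,6R,7S,10E,13Z)-7-[(3E)-4-iodo-3-methylbut-3-en-1-yl]-2,6,10,14-tetramethylhexadeca-2,10,13,15-tetraene-1,7-diol | C=C/C(C)=C\C/C=C(\C)CC[C@@](O)([C@H](C)CC/C=C(\C)CO)CC/C(C)=C/I | intermediate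
24 | B-alkyl-9-borabicyclo[3.3.1]nonane from hydroboration of the terminal vinyl group of 23; primary hydroxyl as its 9-BBN borinate | C1CCC2CCCC1B2CC/C(C)=C\C/C=C(\C)CC[C@@](O)([C@H](C)CC/C=C(\C)COB3C4CCCC3CCC4)CC/C(C)=C/I | intermediate
25 | (1R,4E,7Z,11E)-1-[(2R,5E)-7-hydroxy-6-methylhept-5-en-2-yl]-4,8,12-trimethylcyclotetradeca-4,7,11-trien-1-ol | C/C1=C/C/C=C(\C)CC[C@@](O)([C@H](C)CC/C=C(\C)CO)CC/C(C)=C/CC1 | target

Total step count: 13 (2 for the allylic chloride, 11 on the main line).
Longest linear sequence: 11 steps (steps 3–13, from (R)-citronellal).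

**Steps most likely to fail**

Step 13 (macrocyclisation). Chain growth between two molecules may outrun ring closure; the alkyl group may be lost by protodeboronation or β-hydride elimination before transmetalation; or consumption of 9-BBN by the free hydroxyls may leave hydroboration incomplete or unselective. The fallback sets out from 23 and returns at 25; it closes the same bond by an intramolecular Negishi coupling of a defined alkylzinc reagent. Both hydroxyls of 23 are silylated (TESOTf, 2,6-lutidine) to the bis(triethylsilyl) ether F1. Hydroboration–oxidation of the terminal vinyl group (9-BBN; NaBO3·4H2O) gives the primary homoallylic alcohol F2, which is converted (I2, PPh3, imidazole) into the alkyl iodide F3. Zinc dust with LiCl in THF should insert only into the C(sp3)–I bond to give the alkylzinc iodide F4 (not isolated). After dilution, Pd(PPh3)4 (zerovalent palladium) should cyclise it to the bis-silylated macrocycle F5, and TBAF then gives 25.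

Step 9 (carboalumination and allylation). The alkynyl-substituted π-allylpalladium intermediate may equilibrate and erode the Z geometry; methyl rather than alkenyl may transfer from aluminium; or the silyl alkyne may also be carboaluminated. The fallback sets out from 17 and returns at 20; it separates olefin formation from the coupling and replaces the π-allyl coupling by a copper-catalysed SN2 displacement. The alkenylalane 18 is quenched with iodine to give the (E)-alkenyl iodide F6, whose geometry can be checked before the coupling. Silylation (TESOTf, 2,6-lutidine) gives the bis(triethylsilyl) ether F7. Iodine–magnesium exchange (i-PrMgCl·LiCl, THF) gives the alkenylmagnesium chloride F8 (not isolated), which with Li2CuCl4 (cat.) should displace chloride from 5 at the primary carbon with retention of the allyl geometry to give the fully silylated dienyne F9. Excess TBAF removes all four silyl groups and gives 20.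

Step 5 (asymmetric epoxidation). Facial selectivity may be poor if L-(+)-tartrate and the adjacent R methine are a mismatched pair, and the 2,2-disubstituted epoxy alcohol may be opened by alkoxide before it is tosylated. The fallback sets out from 8 and returns at 15; because the two arms differ only at their far ends, the opposite face can be used if the arms are attached in the opposite order. Epoxidation of 8 with Ti(OiPr)4, D-(−)-diethyl tartrate and t-BuOOH gives the epimeric epoxy alcohol F10 (not isolated) and, after in-situ tosylation, the tosylate F11. The lithio derivative of 14 with BF3·OEt2 opens F11 to the tosyloxy alcohol F12 (not isolated), which NaH in THF closes to the epoxide F13 with the trimethylsilyl group kept. Opening of F13 with the lithio derivative of 11 and BF3·OEt2 gives 15, which is desilylated to 16 as in step 7.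

Further compounds
F1 | step 13 | 1,7-bis(triethylsilyl) ether of 23 | C=C/C(C)=C\C/C=C(\C)CC[C@@](O[Si](CC)(CC)CC)([C@H](C)CC/C=C(\C)CO[Si](CC)(CC)CC)CC/C(C)=C/I
F2 | step 13 | primary alcohol from hydroboration–oxidation of the terminal vinyl group of F1 | OCC/C(C)=C\C/C=C(\C)CC[C@@](O[Si](CC)(CC)CC)([C@H](C)CC/C=C(\C)CO[Si](CC)(CC)CC)CC/C(C)=C/I
F3 | step 13 | primary alkyl iodide from F2 | ICC/C(C)=C\C/C=C(\C)CC[C@@](O[Si](CC)(CC)CC)([C@H](C)CC/C=C(\C)CO[Si](CC)(CC)CC)CC/C(C)=C/I
F4 | step 13 | primary alkylzinc iodide from F3 | I[Zn]CC/C(C)=C\C/C=C(\C)CC[C@@](O[Si](CC)(CC)CC)([C@H](C)CC/C=C(\C)CO[Si](CC)(CC)CC)CC/C(C)=C/I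
F5 | step 13 | bis(triethylsilyl) ether of 25 | C/C1=C/C/C=C(\C)CC[C@@](O[Si](CC)(CC)CC)([C@H](C)CC/C=C(\C)CO[Si](CC)(CC)CC)CC/C(C)=C/CC1
F6 | step 9 | (2E,6R,7R)-7-[(3E)-4-iodo-3-methylbut-3-en-1-yl]-2,6-dimethyl-11-[tri(propan-2-yl)silyl]undec-2-en-10-yne-1,7-diol | I/C=C(\C)CC[C@@](O)([C@H](C)CC/C=C(\C)CO)CCC#C[Si](C(C)C)(C(C)C)C(C)C
F7 | step 9 | 1,7-bis(triethylsilyl) ether of F6 | I/C=C(\C)CC[C@@](O[Si](CC)(CC)CC)([C@H](C)CC/C=C(\C)CO[Si](CC)(CC)CC)CCC#C[Si](C(C)C)(C(C)C)C(C)C
F8 | step 9 | (E)-alkenylmagnesium chloride from F7 | Cl[Mg]/C=C(\C)CC[C@@](O[Si](CC)(CC)CC)([C@H](C)CC/C=C(\C)CO[Si](CC)(CC)CC)CCC#C[Si](C(C)C)(C(C)C)C(C)C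
F9 | step 9 | 1,7-bis(triethylsilyl) ether of 19 | C[Si](C)(C)C#C/C(C)=C\C/C=C(\C)CC[C@@](O[Si](CC)(CC)CC)([C@H](C)CC/C=C(\C)CO[Si](CC)(CC)CC)CCC#C[Si](C(C)C)(C(C)C)C(C)C
F10 | step 5 | [(2R)-2-[(2R)-6-methylhept-5-en-2-yl]oxiran-2-yl]methanol | OC[C@@]1(CO1)[C@H](C)CCC=C(C)C
F11 | step 5 | [(2S)-2-[(2R)-6-methylhept-5-en-2-yl]oxiran-2-yl]methyl 4-methylbenzenesulfonate | Cc1ccc(cc1)S(=O)(=O)OC[C@@]2(CO2)[C@H](C)CCC=C(C)C
F12 | step 5 | (2R)-2-hydroxy-2-[(2R)-6-methylhept-5-en-2-yl]-6-(trimethylsilyl)hex-5-yn-1-yl 4-methylbenzenesulfonate | Cc1ccc(cc1)S(=O)(=O)OC[C@@](O)(CCC#C[Si](C)(C)C)[C@H](C)CCC=C(C)C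
F13 | step 5 | trimethyl{4-[(2R)-2-[(2R)-6-methylhept-5-en-2-yl]oxiran-2-yl]but-1-yn-1-yl}silane | C[Si](C)(C)C#CCC[C@]1(CO1)[C@H](C)CCC=C(C)C
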